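Remark on the chemistry: flavonoid numbering is used (ring C: O1, C2, C3, C4; ring A: C4a, C5 to C8, C8a; second half doubly primed; An = 4-methoxyphenyl), 3,5-bis(benzyloxy)phenol (11) is taken to be a commercial phloroglucinol derivative, and a compound that a step consumes twice is entered twice on its Reactants line.

## The problem

Target 19 is a C2-symmetric 3,3''-biflavanone: two 5,7-dihydroxy-4'-methoxyflavanone units joined through the C3–C3'' bond, which links two tertiary carbons that are each α to a ketone (C4, C4'') and β to an aryl ether oxygen (O1, O1''). The four contiguous stereocenters C2, C3, C3'', C2'' are all S; in each ring C the anisyl group at C2 and the C3–C3'' bond are cis (H2 and H3 syn), and the two halves are homochiral. Attack on a C3 enolate anti to the C2 aryl group does not give this cis relationship, and both kinds of center are labile: C3 epimerizes through the enol, and C2 is lost by E1cB opening of ring C to a 2'-hydroxychalcone or by acid ionization of the p-methoxybenzylic C2–O1 bond. The rings A are phloroglucinol-type (free OH at C5 and C7, nucleophilic at C6 and C8), and the two aryl methyl ethers must outlast whatever frees the four phenols. Two features of the structure open a way around these problems. First, read as a chain, An–C2(O)–C3(C4=O)–C3''(C4''=O)–C2''(O)–An is the twofold syn-aldol adduct of a succinyl unit C4–C3–C3''–C4'' with two molecules of 4-methoxybenzaldehyde (5), and its four centers map with retention onto the exo,exo cis-fused bis-γ-lactone in which the oxygen on C2 acylates C4'' and the oxygen on C2'' acylates C4. Second, in each ring A the ring-fusion carbons C8a (bearing O1) and C4a (bearing C4) are neighbours and the C5 oxygen stands next to C4a: this is the pattern left when an oxygen nucleophile and an acyl group add across the triple bond of a 3,5-dioxygenated benzyne, with the oxygen at the carbon remote from the 3-alkoxy group.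

## Retrosynthesis

**19 ⇒ 18.** Only the four phenolic O–H bonds are cut, leading to the tetra-O-benzyl ether 18. Benzyl is preferred to methyl or silyl because its removal is neutral, spares the aryl methyl ethers and the enolizable C3 centers, and the group is inert to the fluoride used in the key step. The forward reaction is a hydrogenolysis that must stop before the benzylic C2–O1 bonds.

**18 ⇒ 10 + 2 × 15.** In each half the bonds O1–C8a and C4–C4a are cut, four bonds in all, which removes both rings A and opens both rings C. The neighbouring cuts, C3–C3'' (joining two flavanones) or C2–O1 (oxa-Michael addition or substitution), each make or break a bond at a stereocenter; this cut touches none, so all stereochemistry can be settled on an acyclic chain. The rings A become two molecules of aryne 16, released from two molecules of 15. The chain becomes 10, which has neither ring A nor ring C and half the carbon count of 18. The forward reaction asks each alkoxide of 10 to add to the aryne carbon remote from the benzyloxy group, and the resulting aryl anion to be acylated by the amide carbonyl C4 of the same half with closure of a six-membered ring (through 17).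

**10 ⇒ 9 ⇒ 8.** Compound 10 is the bis-silyl ether of diol diamide 9. Diol 9 is reconnected to dilactone 8 by joining the oxygen on C2 to C4'' and the oxygen on C2'' to C4, two bonds that are absent from 19. This is preferred to carrying an open-chain diol with ester or imide groups at C4 and C4'', because such compounds close to 8 by themselves. Dilactone 8 is the rigid, symmetric resting form of the stereotetrad, and its aminolysis installs an acyl acceptor that does not relactonize under basic conditions. The forward steps are acyl substitutions and a silylation that leave the four centers alone.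

**8 ⇒ 7 ⇒ 4 + 2 × 5.** In the open form 7 the bonds C2–C3 and C2''–C3'' (two aldol bonds) are cut, leading to succinyl bis-imide 4 and two molecules of 5; 4 comes from 1 and two molecules of 2. Cutting C3–C3'' instead would again pose the coupling of two stereogenic carbons. The forward reaction asks for two auxiliary-controlled syn-aldol additions of bis-enolate 6. Because both auxiliaries have the same configuration, the homochiral C2-symmetric adduct is the matched outcome, and the lactonization that follows releases the auxiliary.

**15 ⇒ 12 ⇒ 11.** The aryne precursor 15 derives from bromophenol 12 by O-silylation, bromine–lithium exchange with O-to-C silyl shift (13, 14) and triflation. Bromophenol 12 comes from 11 by ortho-bromination.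

## Roads not taken

Alternative 1: Cut C3–C3''. The forward key step is oxidative coupling of the C3 enolate of (2S)-5,7-bis(benzyloxy)-4'-methoxyflavanone A1 (LDA, then CuCl2 or I2); this is the route most chemists would draw first. It fails on structure. The enolate of A1 has the ring oxygen β to the carbanion and undergoes E1cB cleavage of the C2–O1 bond (retro-oxa-Michael opening of ring C), which erases C2. Where coupling does occur, the new bond forms anti to the C2 aryl group and leads to the 2,3-trans series (for example A2). Nothing distinguishes the C2-symmetric from the meso mode of joining C3 to C3''. The chosen plan forms no bond at C2 or C3 after the aldol step.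

Alternative 2: Cut both C2–O1 bonds. The forward key step is a twofold intramolecular oxa-Michael addition of the achiral bis-chalcone A3. All four centers would then be set in a reversible conjugate addition followed by enol protonation, so the C2/C3 relationship falls under thermodynamic control of ring C. A chiral catalyst would have to fix C2 and C2'' while C3 and C3'' are set by protonation. The chosen plan sets each center in a closed aldol transition state and then keeps it out of equilibrium.

Alternative 3: Cut four C–H bonds. The forward key step is a twofold enantioselective syn-hydrogenation of 3,3''-biflavone A4, itself made by Ullmann homocoupling of 3-iodoflavone A5. The idea is attractive because syn addition gives 2,3-cis by itself and one catalyst could set all four centers. However, C2=C3 of A4 is a tetrasubstituted vinylogous-ester double bond flanked by the second chromone in a twisted, biaryl-like diene, a substrate type without close precedent in asymmetric hydrogenation. The C4 carbonyls would compete, and basic additives would epimerize C3 of the product. The step count would be similar, but the stereochemistry would rest on an unprecedented reduction. In the chosen plan the stereocenters come from an aldol of known sense, and only the ring construction is new.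

Key step: step 7

## Route

Step 1
Reactants: 1 succinyl chloride; 2 (4S)-4-benzyl-1,3-oxazolidin-2-one; 2 (4S)-4-benzyl-1,3-oxazolidin-2-one
Product: 4 1,4-bis[(4S)-4-benzyl-2-oxo-1,3-oxazolidin-3-yl]butane-1,4-dione, via N-lithio oxazolidinone 3 (not isolated)
Conditions: 2 (2.1 equiv), n-BuLi (2.1 equiv), THF, −78 °C; then 1 (1.0 equiv), −78 → 0 °C
Reagents that add atoms: none
Why: N-acylation of the lithiated oxazolidinone by an acid chloride, the standard entry to N-acyl oxazolidinones; both acyl chloride groups react, each with one molecule of 2, and no stereocenter is touched.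

Step 2
Reactants: 4 1,4-bis[(4S)-4-benzyl-2-oxo-1,3-oxazolidin-3-yl]butane-1,4-dione; 5 4-methoxybenzaldehyde; 5 4-methoxybenzaldehyde
Product: 8 (3S,3aS,6S,6aS)-3,6-bis(4-methoxyphenyl)tetrahydro-1H,4H-furo[3,4-c]furan-1,4-dione, via bis(dibutylboron) Z,Z-dienolate 6 (not isolated), via bis-aldol diol 7 (not isolated)
Conditions: Bu2BOTf (2.4 equiv), i-Pr2NEt (2.8 equiv), CH2Cl2, −78 → 0 °C; 5 (2.6 equiv), −78 → 0 °C; pH 7 buffer, MeOH, 30% H2O2, 0 °C; crude in CH2Cl2, DMAP (0.2 equiv), rt
Reagents that add atoms: none
Why: Evans syn-aldol addition run in both directions: each C–C bond forms through a chair-like Zimmerman–Traxler transition state of a Z boron enolate, the (S)-benzyl auxiliary fixing C3 and C3'' as S and the syn relationship fixing C2 and C2'' as S, so the matched product is the homochiral C2-symmetric diol 7. In 7 each hydroxyl stands γ to the other imide carbonyl and closes a γ-lactone with loss of 2 (intramolecular acyl transfer from an N-acyl oxazolidinone), which should give the cis-fused dilactone 8 with both aryl groups exo.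

Step 3
Reactants: 8 (3S,3aS,6S,6aS)-3,6-bis(4-methoxyphenyl)tetrahydro-1H,4H-furo[3,4-c]furan-1,4-dione
Product: 9 (2S,3S)-2,3-bis[(S)-hydroxy(4-methoxyphenyl)methyl]-N1,N1,N4,N4-tetramethylbutanediamide
Conditions: Me2NH (2.0 M in THF, 10 equiv), THF, 0 °C → rt
Reagents that add atoms: dimethylamine, CNC
Why: Aminolysis of the strained cis-fused γ-lactones by a nucleophilic secondary amine (acyl C–O cleavage only); the four stereocenters are not involved, and a tertiary hydroxy amide does not relactonize without acid.

Step 4
Reactants: 9 (2S,3S)-2,3-bis[(S)-hydroxy(4-methoxyphenyl)methyl]-N1,N1,N4,N4-tetramethylbutanediamide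
Product: 10 (2S,3S)-2,3-bis[(S)-(4-methoxyphenyl)(trimethylsilyloxy)methyl]-N1,N1,N4,N4-tetramethylbutanediamide
Conditions: TMSCl (2.5 equiv), imidazole (5 equiv), CH2Cl2, 0 °C → rt
Reagents that add atoms: chlorotrimethylsilane, C[Si](C)(C)Cl
Why: Silylation of the secondary alcohols with TMSCl/imidazole; the trimethylsilyl ether is chosen because fluoride in step 7 can unmask the alkoxide while it releases the aryne, so no free hydroxyl proton is present there.

Step 5
Reactants: 11 3,5-bis(benzyloxy)phenol
Product: 12 3,5-bis(benzyloxy)-2-bromophenol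
Conditions: NBS (1.0 equiv), CH2Cl2, −78 °C
Reagents that add atoms: N-bromosuccinimide, O=C1CCC(=O)N1Br
Why: Electrophilic aromatic bromination ortho to the free hydroxyl; the position between OH and one benzyloxy group is less hindered than C4 between two benzyloxy groups, and one equivalent of NBS at low temperature limits polybromination.

Step 6
Reactants: 12 3,5-bis(benzyloxy)-2-bromophenol
Product: 15 3,5-bis(benzyloxy)-2-(trimethylsilyl)phenyl trifluoromethanesulfonate, via aryl trimethylsilyl ether 13 (not isolated), via lithium 2-silylphenoxide 14 (not isolated)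
Conditions: HMDS, THF, 70 °C, then evaporation; n-BuLi (1.1 equiv), THF, −100 → −80 °C; Tf2O (1.2 equiv), −100 °C → rt
Reagents that add atoms: hexamethyldisilazane, C[Si](C)(C)N[Si](C)(C)C; trifluoromethanesulfonic anhydride, O=S(=O)(OS(=O)(=O)C(F)(F)F)C(F)(F)F
Why: O-silylation, bromine–lithium exchange and 1,3 O-to-C silyl migration (retro-Brook rearrangement) place silicon on C2; triflation of the phenoxide then completes the 2-silylaryl triflate, the standard fluoride-triggered aryne precursor.

Step 7
Reactants: 10 (2S,3S)-2,3-bis[(S)-(4-methoxyphenyl)(trimethylsilyloxy)methyl]-N1,N1,N4,N4-tetramethylbutanediamide; 15 3,5-bis(benzyloxy)-2-(trimethylsilyl)phenyl trifluoromethanesulfonate; 15 3,5-bis(benzyloxy)-2-(trimethylsilyl)phenyl trifluoromethanesulfonate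
Product: 18 (2S,2'S,3S,3'S)-5,5',7,7'-tetrakis(benzyloxy)-2,2'-bis(4-methoxyphenyl)-[3,3'-bichromane]-4,4'-dione, via 3,5-bis(benzyloxy)benzyne 16 (not isolated), via dipotassium bis(aminal alkoxide) 17 (not isolated)
Conditions: 10 (1.0 equiv), KF (6 equiv), 18-crown-6 (6 equiv), THF, 0 °C; 15 (2.2 equiv), added over 2 h, 0 °C → rt; sat. aq. NH4Cl
Reagents that add atoms: none
Why: Proposed new method: fluoride strips the two O–SiMe3 groups of 10 and in parallel turns each molecule of 15 into aryne 16; each potassium alkoxide adds to the aryne carbon remote from the 3-benzyloxy group (the more electrophilic terminus of the distorted triple bond, with the developing carbanion placed next to the inductively withdrawing C–O bond), and the resulting aryl anion, with no O–H or N–H proton in reach, attacks the amide carbonyl C4 of its own half to give the tetrahedral bis(aminal alkoxide) 17, which should collapse to diketone 18 only on aqueous work-up. The stoichiometry is one molecule of 10 to two molecules of 15, one aryne for each half of the C2-symmetric chain. The closest known reaction type is the fluoride-mediated annulation of 2-silylaryl triflates with salicylate esters to xanthones (phenoxide addition to the aryne, then acylation of the aryl anion by the ester); here an aliphatic alkoxide and a tertiary amide take these roles. Each ring C closes by 6-exo-trig attack of the aryl carbanion on C4 (C4a–C4 bond) after the intermolecular O1–C8a bond has formed; attack on the other amide would need a seven-membered transition state. No stereocenter is created and no bond to C2, C3, C3'' or C2'' is broken, so the (S,S,S,S) array of 10 should pass into 18 unchanged, and C3 is never an enolizable ketone while base is present. The step needs regioselectivity at the aryne, secured by the benzyloxy group beside the triple bond (O at C8a, acyl at C4a next to C5–O), and acyl capture in preference to protonation, secured by the aprotic medium and the silyl-masked hydroxyls.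

Step 8
Reactants: 18 (2S,2'S,3S,3'S)-5,5',7,7'-tetrakis(benzyloxy)-2,2'-bis(4-methoxyphenyl)-[3,3'-bichromane]-4,4'-dione
Product: 19 (2S,2'S,3S,3'S)-5,5',7,7'-tetrahydroxy-2,2'-bis(4-methoxyphenyl)-[3,3'-bichromane]-4,4'-dione (CNP0260837.7)
Conditions: H2 (1 atm), Pd/C (10 wt% Pd), EtOAc–MeOH, rt
Reagents that add atoms: none
Why: Hydrogenolysis of the four aryl benzyl ethers under neutral conditions; the aryl methyl ethers are inert, and without acid or base neither C3 (enolization) nor C2 (ring opening) can epimerize.

## Compound list

1 | succinyl chloride | O=C(Cl)CCC(=O)Cl | starting material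
2 | (4S)-4-benzyl-1,3-oxazolidin-2-one | O=C1N[C@@H](Cc2ccccc2)CO1 | starting material
3 | lithium (4S)-4-benzyl-2-oxo-1,3-oxazolidin-3-ide | [Li+].O=C1[N-][C@@H](Cc2ccccc2)CO1 | intermediate
4 | 1,4-bis[(4S)-4-benzyl-2-oxo-1,3-oxazolidin-3-yl]butane-1,4-dione | O=C(CCC(=O)N1[C@@H](Cc2ccccc2)COC1=O)N1[C@@H](Cc2ccccc2)COC1=O | intermediate
5 | 4-methoxybenzaldehyde | COc1ccc(C=O)cc1 | starting material
6 | (1Z,3Z)-1,4-bis[(4S)-4-benzyl-2-oxo-1,3-oxazolidin-3-yl]-1,4-bis[(dibutylboranyl)oxy]buta-1,3-diene | CCCCB(CCCC)O/C(=C\C=C(/OB(CCCC)CCCC)N1[C@@H](Cc2ccccc2)COC1=O)N1[C@@H](Cc2ccccc2)COC1=O | intermediate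
7 | (2S,3S)-1,4-bis[(4S)-4-benzyl-2-oxo-1,3-oxazolidin-3-yl]-2,3-bis[(S)-hydroxy(4-methoxyphenyl)methyl]butane-1,4-dione | COc1ccc(cc1)[C@@H](O)[C@@H](C(=O)N1[C@@H](Cc2ccccc2)COC1=O)[C@H](C(=O)N1[C@@H](Cc2ccccc2)COC1=O)[C@H](O)c1ccc(OC)cc1 | intermediate
8 | (3S,3aS,6S,6aS)-3,6-bis(4-methoxyphenyl)tetrahydro-1H,4H-furo[3,4-c]furan-1,4-dione | COc1ccc(cc1)[C@H]1OC(=O)[C@H]2[C@@H]1C(=O)O[C@@H]2c1ccc(OC)cc1 | intermediate
9 | (2S,3S)-2,3-bis[(S)-hydroxy(4-methoxyphenyl)methyl]-N1,N1,N4,N4-tetramethylbutanediamide | COc1ccc(cc1)[C@@H](O)[C@@H](C(=O)N(C)C)[C@H](C(=O)N(C)C)[C@H](O)c1ccc(OC)cc1 | intermediate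
10 | (2S,3S)-2,3-bis[(S)-(4-methoxyphenyl)(trimethylsilyloxy)methyl]-N1,N1,N4,N4-tetramethylbutanediamide | COc1ccc(cc1)[C@@H](O[Si](C)(C)C)[C@@H](C(=O)N(C)C)[C@H](C(=O)N(C)C)[C@H](O[Si](C)(C)C)c1ccc(OC)cc1 | intermediate
11 | 3,5-bis(benzyloxy)phenol | Oc1cc(OCc2ccccc2)cc(OCc2ccccc2)c1 | starting material
12 | 3,5-bis(benzyloxy)-2-bromophenol | Oc1cc(OCc2ccccc2)cc(OCc2ccccc2)c1Br | intermediate
13 | [3,5-bis(benzyloxy)-2-bromophenoxy]trimethylsilane | C[Si](C)(C)Oc1cc(OCc2ccccc2)cc(OCc2ccccc2)c1Br | intermediate
14 | lithium 3,5-bis(benzyloxy)-2-(trimethylsilyl)phenolate | [Li+].[O-]c1cc(OCc2ccccc2)cc(OCc2ccccc2)c1[Si](C)(C)C | intermediate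
15 | 3,5-bis(benzyloxy)-2-(trimethylsilyl)phenyl trifluoromethanesulfonate | C[Si](C)(C)c1c(OCc2ccccc2)cc(OCc2ccccc2)cc1OS(=O)(=O)C(F)(F)F | intermediate
16 | 3,5-bis(benzyloxy)benzyne (1,2-didehydro-3,5-bis(benzyloxy)benzene) | C1(OCc2ccccc2)=CC(OCc2ccccc2)=CC#C1 | intermediate
17 | dipotassium (2S,2'S,3S,3'S)-5,5',7,7'-tetrakis(benzyloxy)-4,4'-bis(dimethylamino)-2,2'-bis(4-methoxyphenyl)-[3,3'-bichromane]-4,4'-bis(olate), C4 and C4' undefined | [K+].[K+].COc1ccc(cc1)[C@H]1Oc2cc(OCc3ccccc3)cc(OCc3ccccc3)c2C([O-])(N(C)C)[C@H]1[C@@H]1C([O-])(N(C)C)c2c(OCc3ccccc3)cc(OCc3ccccc3)cc2O[C@@H]1c1ccc(OC)cc1 | intermediate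
18 | (2S,2'S,3S,3'S)-5,5',7,7'-tetrakis(benzyloxy)-2,2'-bis(4-methoxyphenyl)-[3,3'-bichromane]-4,4'-dione | COc1ccc(cc1)[C@H]1Oc2cc(OCc3ccccc3)cc(OCc3ccccc3)c2C(=O)[C@H]1[C@@H]1C(=O)c2c(OCc3ccccc3)cc(OCc3ccccc3)cc2O[C@@H]1c1ccc(OC)cc1 | intermediate
19 | (2S,2'S,3S,3'S)-5,5',7,7'-tetrahydroxy-2,2'-bis(4-methoxyphenyl)-[3,3'-bichromane]-4,4'-dione (CNP0260837.7) | COc1ccc([C@H]2Oc3cc(O)cc(O)c3C(=O)[C@H]2[C@@H]2C(=O)c3c(O)cc(O)cc3O[C@@H]2c2ccc(OC)cc2)cc1 | target

## Step count and risks

Total step count: 8. Longest linear sequence: 6 steps (1, 2, 3, 4, 7, 8); the aryne branch (steps 5 and 6) joins at step 7.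

**Step 7 (key step, proposed new method).** Most likely to go wrong is protonation of the aryl anion before it reaches the amide carbonyl, since the anion is a very strong base and trace water or a C–H acid quenches it; this leaves a simple aryl ether without the C4–C4a bond. Also possible are retro-aldol fragmentation of the β-alkoxide amide before an aryne is at hand, and, less likely, addition at the proximal aryne carbon. The fallback uses two known operations, sets out from 9 (with two molecules of 15) and returns at 18. Under the established conditions for O–H insertion of arynes into aliphatic alcohols (KF, 18-crown-6, THF, rt), the free diol 9 is O-arylated at both hydroxyls by the aryne from 15 to give (2S,3S)-2,3-bis[(S)-[3,5-bis(benzyloxy)phenoxy](4-methoxyphenyl)methyl]-N1,N1,N4,N4-tetramethylbutanediamide F1. This ether is also the product that premature protonation in step 7 would leave. Electrophilic amide activation (Tf2O, 2-fluoropyridine, CH2Cl2, −78 → 0 °C, then aqueous NaHCO3) then effects an intramolecular Friedel–Crafts acylation of each phloroglucinol-type ring. Its two positions ortho to the ether oxygen are equivalent, so no regiochemical question arises, and hydrolysis of the iminium ions gives 18.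

**Step 2.** The second enolization has to occur next to an existing enolate and may be incomplete. Facial control may erode in the second aldol addition, where the enolate carbon carries a stereogenic substituent. Premature lactonization of the first aldolate onto the far imide would remove the second auxiliary before it has acted. The fallback replaces auxiliary control by resolution, sets out from 5 and returns at 8. Commercial N,N,N',N'-tetramethylsuccinamide is deprotonated twice (LDA, THF, −78 °C) and added to two molecules of 5 to give 2,3-bis[hydroxy(4-methoxyphenyl)methyl]-N1,N1,N4,N4-tetramethylbutanediamide F2 as a racemic mixture of diastereomers. TsOH in toluene closes both lactones; because the p-methoxybenzylic C–O bonds ionize reversibly under acid, the material should funnel to the racemic exo,exo dilactone rac-(3S*,3aS*,6S*,6aS*)-3,6-bis(4-methoxyphenyl)tetrahydro-1H,4H-furo[3,4-c]furan-1,4-dione F3. Aminolysis with (S)-1-phenylethylamine gives two diastereomeric bis(hydroxy amides), (2S,3S)-2,3-bis[(S)-hydroxy(4-methoxyphenyl)methyl]-N1,N4-bis[(S)-1-phenylethyl]butanediamide F4 and (2R,3R)-2,3-bis[(R)-hydroxy(4-methoxyphenyl)methyl]-N1,N4-bis[(S)-1-phenylethyl]butanediamide F5, which are separated by crystallization or chromatography. Warm dilute acid relactonizes F4 to enantiopure 8.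

**Step 3.** The amine may act as a base and trigger β-elimination across C3–C2 (E1cB opening of the lactone C–O bond to a cinnamamide), or the hydroxy amide may revert to the lactone during concentration or chromatography. The fallback sets out from 8 and returns at 10, skipping 9. Silyl-aminolysis with (dimethylamino)trimethylsilane (toluene, 60 °C) opens each lactone and delivers the oxygen directly as its trimethylsilyl ether, so no free alkoxide or hydroxyl is present; no new compound is made (F0).

**Step 8.** Hydrogenolysis of the benzylic C2–O1 bonds (each a p-methoxybenzylic aryl ether) or reduction of the C4 carbonyls may compete with O-debenzylation. The fallback sets out from 18 and returns at 19 by changing the mode of C–O cleavage from reductive to heterolytic: BCl3 with pentamethylbenzene as cation scavenger (CH2Cl2, −78 °C) removes aryl benzyl ethers and spares aryl methyl ethers and ketones; no new compound is made (F0).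

## Further compounds

F1 | step 7 | (2S,3S)-2,3-bis[(S)-[3,5-bis(benzyloxy)phenoxy](4-methoxyphenyl)methyl]-N1,N1,N4,N4-tetramethylbutanediamide | COc1ccc(cc1)[C@@H](Oc1cc(OCc2ccccc2)cc(OCc2ccccc2)c1)[C@@H](C(=O)N(C)C)[C@H](C(=O)N(C)C)[C@H](Oc1cc(OCc2ccccc2)cc(OCc2ccccc2)c1)c1ccc(OC)cc1
F2 | step 2 | 2,3-bis[hydroxy(4-methoxyphenyl)methyl]-N1,N1,N4,N4-tetramethylbutanediamide (racemic diastereomer mixture) | COc1ccc(cc1)C(O)C(C(=O)N(C)C)C(C(=O)N(C)C)C(O)c1ccc(OC)cc1
F3 | step 2 | rac-(3S*,3aS*,6S*,6aS*)-3,6-bis(4-methoxyphenyl)tetrahydro-1H,4H-furo[3,4-c]furan-1,4-dione (racemate, relative configuration shown) | COc1ccc(cc1)[C@H]1OC(=O)[C@H]2[C@@H]1C(=O)O[C@@H]2c1ccc(OC)cc1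
F4 | step 2 | (2S,3S)-2,3-bis[(S)-hydroxy(4-methoxyphenyl)methyl]-N1,N4-bis[(S)-1-phenylethyl]butanediamide | COc1ccc(cc1)[C@@H](O)[C@@H](C(=O)N[C@@H](C)c1ccccc1)[C@H](C(=O)N[C@@H](C)c1ccccc1)[C@H](O)c1ccc(OC)cc1
F5 | step 2 | (2R,3R)-2,3-bis[(R)-hydroxy(4-methoxyphenyl)methyl]-N1,N4-bis[(S)-1-phenylethyl]butanediamide | COc1ccc(cc1)[C@H](O)[C@H](C(=O)N[C@@H](C)c1ccccc1)[C@@H](C(=O)N[C@@H](C)c1ccccc1)[C@@H](O)c1ccc(OC)cc1
F0 | step 3 | none | none
F0 | step 8 | none | none
A1 | alternative 1 | (2S)-5,7-bis(benzyloxy)-2-(4-methoxyphenyl)chroman-4-one | COc1ccc(cc1)[C@@H]1CC(=O)c2c(OCc3ccccc3)cc(OCc3ccccc3)cc2O1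
A2 | alternative 1 | (2S,2'S,3R,3'R)-5,5',7,7'-tetrakis(benzyloxy)-2,2'-bis(4-methoxyphenyl)-[3,3'-bichromane]-4,4'-dione (2,3-trans,2'',3''-trans isomer) | COc1ccc(cc1)[C@H]1Oc2cc(OCc3ccccc3)cc(OCc3ccccc3)c2C(=O)[C@@H]1[C@H]1C(=O)c2c(OCc3ccccc3)cc(OCc3ccccc3)cc2O[C@@H]1c1ccc(OC)cc1
A3 | alternative 2 | (2E,3E)-1,4-bis[2,4-bis(benzyloxy)-6-hydroxyphenyl]-2,3-bis(4-methoxybenzylidene)butane-1,4-dione | COc1ccc(/C=C(/C(=O)c2c(O)cc(OCc3ccccc3)cc2OCc2ccccc2)\C(=C/c2ccc(OC)cc2)C(=O)c2c(O)cc(OCc3ccccc3)cc2OCc2ccccc2)cc1
A4 | alternative 3 | 5,5',7,7'-tetrakis(benzyloxy)-2,2'-bis(4-methoxyphenyl)-4H,4'H-[3,3'-bichromene]-4,4'-dione | COc1ccc(cc1)-c1oc2cc(OCc3ccccc3)cc(OCc3ccccc3)c2c(=O)c1-c1c(-c2ccc(OC)cc2)oc2cc(OCc3ccccc3)cc(OCc3ccccc3)c2c1=O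
A5 | alternative 3 | 5,7-bis(benzyloxy)-3-iodo-2-(4-methoxyphenyl)-4H-chromen-4-one | COc1ccc(cc1)-c1oc2cc(OCc3ccccc3)cc(OCc3ccccc3)c2c(=O)c1I
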